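**Retrosynthetic overview**

1. The target comes from its tris-MOM ether by one final acid-catalysed removal of the three phenol protecting groups; the tris-MOM triamide comes from the N1,N10-diamide by acylation of the one remaining amine, N5.
2. The N1,N10-diamide is cut at the bond between N5 and the three-carbon chain (reductive amination) into a mono-acylated 1,4-diaminobutane and an N-acyl-3-aminopropanal, the latter made from 3-aminopropan-1-ol.
3. All three acyl groups come from one crystalline pentafluorophenyl ester of MOM-protected p-coumaric acid, used once in each of three separate amide-forming steps.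
4. The MOM-protected p-coumaric acid is cut at its Cα=Cβ bond into 4-(methoxymethoxy)benzaldehyde and malonic acid; this key C–C bond is made by an intermolecular aldol-type (Knoevenagel–Doebner) condensation that also fixes the E geometry.
5. No ring is formed anywhere: the three benzene rings are bought intact in 4-hydroxybenzaldehyde.

Assumption: the target has no stereocentre and is achiral, so "single enantiomer" is read as the single geometric isomer with all three alkenes E.

**Route**

Step 1
Reactants: 1 4-hydroxybenzaldehyde; 2 chloromethyl methyl ether (MOMCl)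
Product: 3 4-(methoxymethoxy)benzaldehyde
Conditions: MOMCl (1.3 equiv), K2CO3 (2 equiv), acetone, 0 °C to rt, 6 h
Reagents that add atoms: chloromethyl methyl ether (2), COCCl
Why: Williamson-type O-alkylation: the acidic para-formyl phenol is deprotonated by K2CO3 and the phenoxide displaces chloride from the very electrophilic α-chloro ether, giving an acetal that is inert to all the basic, oxidising and reducing steps that follow.

Step 2
Reactants: 3 4-(methoxymethoxy)benzaldehyde; 4 malonic acid
Product: 6 (E)-3-[4-(methoxymethoxy)phenyl]prop-2-enoic acid, via arylidenemalonic acid 5 (not isolated)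
Conditions: malonic acid (2 equiv), pyridine, piperidine (0.1 equiv), 90 °C, 5 h; then ice-water, cold 1 M HCl to pH 3–4, filter
Reagents that add atoms: malonic acid (4), OC(=O)CC(=O)O
Why: Knoevenagel condensation with Doebner modification, an intermolecular aldol-type condensation: the piperidine-activated aldehyde is attacked by the malonate enolate, dehydration gives 5, and decarboxylation in hot pyridine gives the conjugated acid with the thermodynamically favoured E alkene (J about 16 Hz), while the MOM acetal is untouched by amine bases.

Step 3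
Reactants: 6 (E)-3-[4-(methoxymethoxy)phenyl]prop-2-enoic acid; 7 pentafluorophenol
Product: 9 pentafluorophenyl (E)-3-[4-(methoxymethoxy)phenyl]prop-2-enoate, via O-acylisourea 8 (not isolated)
Conditions: C6F5OH (1.1 equiv), DCC (1.1 equiv), EtOAc, 0 °C to rt, 12 h; filter off the urea, recrystallise
Reagents that add atoms: pentafluorophenol (7), Oc1c(F)c(F)c(F)c(F)c1F
Why: Carbodiimide (Steglich-type) esterification: the acid adds to DCC to give O-acylisourea 8, which the acidic phenol intercepts under neutral conditions that spare the MOM acetal and the E alkene, giving a crystalline active ester that can be purified and dosed exactly.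

Step 4
Reactants: 9 pentafluorophenyl (E)-3-[4-(methoxymethoxy)phenyl]prop-2-enoate; 10 1,4-diaminobutane (putrescine)
Product: 11 (E)-N-(4-aminobutyl)-3-[4-(methoxymethoxy)phenyl]prop-2-enamide
Conditions: 1,4-diaminobutane (8 equiv), CH2Cl2, 0 °C, 9 in CH2Cl2 added over 2 h; rt, 1 h; wash with 1 M NaOH and brine
Reagents that add atoms: 1,4-diaminobutane (10), NCCCCN
Why: Active-ester aminolysis under statistical control: with an eightfold excess of the symmetric diamine and slow addition each ester molecule meets free diamine and not product, so monoacylation dominates, and the excess diamine and the pentafluorophenolate are washed out with aqueous base.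

Step 5
Reactants: 9 pentafluorophenyl (E)-3-[4-(methoxymethoxy)phenyl]prop-2-enoate; 12 3-aminopropan-1-ol
Product: 13 (E)-N-(3-hydroxypropyl)-3-[4-(methoxymethoxy)phenyl]prop-2-enamide
Conditions: 3-aminopropan-1-ol (1.5 equiv), THF, 0 °C to rt, 2 h; wash with saturated aqueous NaHCO3
Reagents that add atoms: 3-aminopropan-1-ol (12), NCCCO
Why: Chemoselective active-ester aminolysis: the primary amine is far more nucleophilic than the primary alcohol toward a pentafluorophenyl ester, so only the amide forms and the hydroxyl stays free.

Step 6
Reactants: 13 (E)-N-(3-hydroxypropyl)-3-[4-(methoxymethoxy)phenyl]prop-2-enamide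
Product: 14 (E)-3-[4-(methoxymethoxy)phenyl]-N-(3-oxopropyl)prop-2-enamide
Conditions: Dess–Martin periodinane (1.3 equiv), pyridine (3 equiv), CH2Cl2, 0 °C to rt, 1.5 h; aqueous Na2S2O3/NaHCO3 work-up; used at once
Reagents that add atoms: none
Why: Dess–Martin oxidation: ligand exchange of the primary alcohol at iodine and loss of acetic acid give the aldehyde without over-oxidation, and the pyridine-buffered neutral conditions leave the MOM acetal, the secondary amide and the E alkene untouched.

Step 7
Reactants: 11 (E)-N-(4-aminobutyl)-3-[4-(methoxymethoxy)phenyl]prop-2-enamide; 14 (E)-3-[4-(methoxymethoxy)phenyl]-N-(3-oxopropyl)prop-2-enamide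
Product: 16 N1,N10-bis[(E)-4-(methoxymethoxy)cinnamoyl]spermidine, via imine 15 (not isolated)
Conditions: 11 (1.2 equiv), 3 Å molecular sieves, MeOH, rt, 3 h; then NaBH4 (1.5 equiv), 0 °C, 30 min; chromatography (CH2Cl2/MeOH/NH3)
Reagents that add atoms: none
Why: Stepwise reductive amination: the primary amine condenses with the unhindered aldehyde to imine 15 before any hydride is present, which suppresses double alkylation, and NaBH4 at 0 °C then reduces only the C=N bond and not the cinnamamide C=C or C=O.

Step 8
Reactants: 16 N1,N10-bis[(E)-4-(methoxymethoxy)cinnamoyl]spermidine; 9 pentafluorophenyl (E)-3-[4-(methoxymethoxy)phenyl]prop-2-enoate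
Product: 17 N1,N5,N10-tris[(E)-4-(methoxymethoxy)cinnamoyl]spermidine
Conditions: 9 (1.3 equiv), iPr2NEt (2 equiv), DMF, rt to 45 °C, 16 h, in the dark
Reagents that add atoms: none
Why: Active-ester aminolysis (amide bond formation): the secondary amine N5 is the only nucleophilic nitrogen left, the two amide NH groups and the masked phenols cannot compete, and the electron-rich β-aryl enoate is too poor a Michael acceptor for aza-Michael addition to interfere.

Step 9
Reactants: 17 N1,N5,N10-tris[(E)-4-(methoxymethoxy)cinnamoyl]spermidine
Product: 18 N1,N5,N10-tri-(E)-p-coumaroylspermidine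
Conditions: 1 M HCl in MeOH/THF (3:1), 45 °C, 3 h, in the dark; evaporate, chromatograph (CH2Cl2/MeOH)
Reagents that add atoms: none
Why: Acid-catalysed acetal solvolysis (MOM deprotection by transacetalisation to methanol): the aryl MOM ethers are cleaved under conditions far too mild to touch the three amides or isomerise the E alkenes, and the only by-product is volatile.

**Compound list**

1 | 4-hydroxybenzaldehyde | O=Cc1ccc(O)cc1 | starting material
2 | chloromethyl methyl ether (MOMCl) | COCCl | starting material
3 | 4-(methoxymethoxy)benzaldehyde | COCOc1ccc(C=O)cc1 | intermediate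
4 | malonic acid | OC(=O)CC(=O)O | starting material
5 | 2-[4-(methoxymethoxy)benzylidene]malonic acid (arylidenemalonic acid) | COCOc1ccc(C=C(C(=O)O)C(=O)O)cc1 | intermediate (not isolated)
6 | (E)-3-[4-(methoxymethoxy)phenyl]prop-2-enoic acid | COCOc1ccc(/C=C/C(=O)O)cc1 | intermediate
7 | pentafluorophenol | Oc1c(F)c(F)c(F)c(F)c1F | starting material
8 | N,N'-dicyclohexyl-O-[(E)-4-(methoxymethoxy)cinnamoyl]isourea (O-acylisourea) | COCOc1ccc(/C=C/C(=O)OC(=NC2CCCCC2)NC2CCCCC2)cc1 | intermediate (not isolated)
9 | pentafluorophenyl (E)-3-[4-(methoxymethoxy)phenyl]prop-2-enoate | COCOc1ccc(/C=C/C(=O)Oc2c(F)c(F)c(F)c(F)c2F)cc1 | intermediate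
10 | 1,4-diaminobutane (putrescine) | NCCCCN | starting material
11 | (E)-N-(4-aminobutyl)-3-[4-(methoxymethoxy)phenyl]prop-2-enamide | COCOc1ccc(/C=C/C(=O)NCCCCN)cc1 | intermediate
12 | 3-aminopropan-1-ol | NCCCO | starting material
13 | (E)-N-(3-hydroxypropyl)-3-[4-(methoxymethoxy)phenyl]prop-2-enamide | COCOc1ccc(/C=C/C(=O)NCCCO)cc1 | intermediate
14 | (E)-3-[4-(methoxymethoxy)phenyl]-N-(3-oxopropyl)prop-2-enamide | COCOc1ccc(/C=C/C(=O)NCCC=O)cc1 | intermediate
15 | imine of amine 11 and aldehyde 14 (C=N geometry not defined) | COCOc1ccc(/C=C/C(=O)NCCCCN=CCCNC(=O)/C=C/c2ccc(OCOC)cc2)cc1 | intermediate (not isolated)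
16 | N1,N10-bis[(E)-4-(methoxymethoxy)cinnamoyl]spermidine | COCOc1ccc(/C=C/C(=O)NCCCCNCCCNC(=O)/C=C/c2ccc(OCOC)cc2)cc1 | intermediate
17 | N1,N5,N10-tris[(E)-4-(methoxymethoxy)cinnamoyl]spermidine | COCOc1ccc(/C=C/C(=O)NCCCCN(CCCNC(=O)/C=C/c2ccc(OCOC)cc2)C(=O)/C=C/c2ccc(OCOC)cc2)cc1 | intermediate
18 | N1,N5,N10-tri-(E)-p-coumaroylspermidine | O=C(/C=C/c1ccc(O)cc1)NCCCCN(CCCNC(=O)/C=C/c1ccc(O)cc1)C(=O)/C=C/c1ccc(O)cc1 | target

**Totals**

Total step count: 9. Longest linear sequence: 8 steps (1 → 3 → 6 → 9 → 13 → 14 → 16 → 17 → 18); step 4 (9 → 11) is a one-step side branch that joins at step 7.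

**Three steps most likely to fail, with fallbacks**

Step 7 (reductive amination). The risks are decomposition of the β-amido aldehyde 14 before it condenses and double alkylation of amine 11. The fallback buys the triamine skeleton intact and masks N5 instead of forming its C–N bond; it sets out from ester 9 and comes back at 16. Commercial spermidine, N-(3-aminopropyl)butane-1,4-diamine, is treated with aqueous formaldehyde (1.0 equiv, water, 0 °C to rt), which closes the 1,3-diamine part to 1-(4-aminobutyl)hexahydropyrimidine F1, in which N5 is tertiary. Ester 9 (2.2 equiv, iPr2NEt, DMF, rt to 40 °C) then acylates the primary amine and the ring NH and gives 1-[(E)-4-(methoxymethoxy)cinnamoyl]-3-{4-[(E)-4-(methoxymethoxy)cinnamoylamino]butyl}hexahydropyrimidine F2. Heating F2 with malonic acid 4 and pyridine in ethanol passes the aminal CH2 on to malonic acid in a Knoevenagel reaction and releases diamide 16; these buffered conditions are those of step 2 and leave the MOM acetals intact.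

Step 4 (monoacylation of the symmetric diamine). The risks are bis-acylation and loss of the polar amine 11 into the aqueous phase when the excess diamine is washed out. The fallback replaces statistical control by a protecting group that is orthogonal to MOM; it sets out from ester 9 and comes back at 11. Commercial N-Fmoc-1,4-diaminobutane hydrochloride is acylated with 9 in CH2Cl2/saturated aqueous NaHCO3 (0 °C to rt) and gives 9H-fluoren-9-ylmethyl N-{4-[(E)-3-[4-(methoxymethoxy)phenyl]prop-2-enoylamino]butyl}carbamate F3. Piperidine in DMF (1:4, rt, 30 min) then removes the Fmoc group by β-elimination, conditions to which the MOM acetal and the cinnamamide are inert, and gives amine 11.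

Step 9 (global MOM removal). The risks are incomplete cleavage of one of the three acetals and acid-promoted side reactions of the freed electron-rich phenols with formaldehyde equivalents. The fallback changes the phenol protecting group to acetate, which is removed by mild base; it sets out from 1 and comes back at 18. Aldehyde 1 and malonic acid 4 are condensed with the phenol free (pyridine, catalytic piperidine, 60 °C, kept below 70 °C to avoid decarboxylation to the vinylphenol), which gives (E)-4-hydroxycinnamic acid F5 via 2-(4-hydroxybenzylidene)malonic acid F4 (not isolated). Acetic anhydride in pyridine, then water, gives (E)-4-acetoxycinnamic acid F6. Oxalyl chloride with catalytic DMF in CH2Cl2 gives (E)-4-acetoxycinnamoyl chloride F7. F7 (3.6 equiv) acylates all three nitrogens of commercial spermidine under two-phase Schotten–Baumann conditions (CH2Cl2, saturated aqueous NaHCO3, 0 °C) and gives N1,N5,N10-tris[(E)-4-acetoxycinnamoyl]spermidine F8. Catalytic K2CO3 in MeOH at rt transfers the three acetyl groups to methanol and gives 18.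

**Further compounds**

F1 | step 7 | 1-(4-aminobutyl)hexahydropyrimidine | NCCCCN1CCCNC1
F2 | step 7 | 1-[(E)-4-(methoxymethoxy)cinnamoyl]-3-{4-[(E)-4-(methoxymethoxy)cinnamoylamino]butyl}hexahydropyrimidine | COCOc1ccc(/C=C/C(=O)NCCCCN2CCCN(C(=O)/C=C/c3ccc(OCOC)cc3)C2)cc1
F3 | step 4 | 9H-fluoren-9-ylmethyl N-{4-[(E)-3-[4-(methoxymethoxy)phenyl]prop-2-enoylamino]butyl}carbamate | COCOc1ccc(/C=C/C(=O)NCCCCNC(=O)OCC2c3ccccc3-c3ccccc32)cc1
F4 | step 9 | 2-(4-hydroxybenzylidene)malonic acid | OC(=O)C(=Cc1ccc(O)cc1)C(=O)O
F5 | step 9 | (E)-4-hydroxycinnamic acid (p-coumaric acid) | OC(=O)/C=C/c1ccc(O)cc1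
F6 | step 9 | (E)-4-acetoxycinnamic acid | CC(=O)Oc1ccc(/C=C/C(=O)O)cc1
F7 | step 9 | (E)-4-acetoxycinnamoyl chloride | CC(=O)Oc1ccc(/C=C/C(=O)Cl)cc1
F8 | step 9 | N1,N5,N10-tris[(E)-4-acetoxycinnamoyl]spermidine | CC(=O)Oc1ccc(/C=C/C(=O)NCCCCN(CCCNC(=O)/C=C/c2ccc(OC(C)=O)cc2)C(=O)/C=C/c2ccc(OC(C)=O)cc2)cc1
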